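The hydroazulene is disconnected at C6–C7 and C3–C4 (cycloheptene C1–C7: C1 angelate carbinol, C3 methylated alkene carbon, C5 aroyloxy carbinol, C6/C7 fusion carbons; cyclopentane C7–C8–C9–C10–C6, C10 the isopropyl carbinol). Since the C5 oxygen is carried by the central atom of the C4–C5–C6 triad, which faces the C7–C1–C2–C3 tetrad, and C8–C9–C10 already joins C6 to C7, one intramolecular (4+3) cycloaddition of an oxyallyl cation onto a tethered (E,E)-diene should close both rings and set C3, C6 and C7 from C10. The precursor is an open-chain (S)-dichloromethyl ketone with a silylated tertiary carbinol; its extra chlorine stabilises the cation and is removed by zinc in the same flask.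

Key step: step 11

Remark: α/β refer to the bicycle drawn with the C7 methyl up (β); systematic names use azulene locants (C1 = 8, C2 = 7, C3 = 6, C4 = 5, C5 = 4, C6 = 3a, C7 = 8a, C8 = 1, C9 = 2, C10 = 3); the C4 chloride of 17 is taken as an epimer mixture that the zinc reduction erases; crotonaldehyde is used as its commercial (E)-isomer.

Step 1
Reactants: 1 (E)-but-2-enal; 2 2-(triphenylphosphoranylidene)propanal
Product: 3 (2E,4E)-2-methylhexa-2,4-dienal
Conditions: 1 (excess), PhMe, 80 °C
Reagents that add atoms: none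
Why: Wittig olefination with a formyl-stabilised ylide is E-selective, so the trisubstituted alkene (later C7=C1) should form E next to the existing E-alkene, and the excess of the volatile enal suppresses a second homologation.

Step 2
Reactants: 3 (2E,4E)-2-methylhexa-2,4-dienal
Product: 4 (3E,5E)-3-methylhepta-1,3,5-triene
Conditions: Ph3PCH3Br, KOtBu, THF, 0 °C → rt
Reagents that add atoms: methyltriphenylphosphonium bromide, C[P+](c1ccccc1)(c1ccccc1)c1ccccc1.[Br-]
Why: Wittig methylenation of an enal proceeds by 1,2-addition and leaves the two existing alkenes and their geometry untouched.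

Step 3
Reactants: 5 4-methylpent-2-yn-1-ol
Product: 7 (2Z)-3-iodo-4-methylpent-2-en-1-ol, via cyclic alkenylalanate 6 (not isolated)
Conditions: NaAlH2(OCH2CH2OMe)2, THF, 0 °C → rt; then I2, THF, −78 → 0 °C
Reagents that add atoms: iodine, II
Why: Alkoxide-directed trans-hydroalumination of the propargylic alcohol places aluminium on C3 in a five-membered chelate, and iodinolysis with retention should give the Z-iodoalkene (iodine cis to CH2OH) regio- and stereospecifically.

Step 4
Reactants: 4 (3E,5E)-3-methylhepta-1,3,5-triene; 7 (2Z)-3-iodo-4-methylpent-2-en-1-ol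
Product: 9 (2E,6E,8E)-6-methyl-3-(propan-2-yl)deca-2,6,8-trien-1-ol, via alkylborane 8 (not isolated)
Conditions: 9-BBN-H (9-borabicyclo[3.3.1]nonane), THF, 0 °C → rt; then 7, PdCl2(dppf) (5 mol %), AsPh3, Cs2CO3, DMF/H2O, rt
Reagents that add atoms: none
Why: The borane should hydroborate only the terminal vinyl group (anti-Markovnikov), and the B-alkyl Suzuki–Miyaura coupling proceeds with retention at the iodoalkene, so the chain ends cis to CH2OH and the isopropyl group trans (2E).

Step 5
Reactants: 9 (2E,6E,8E)-6-methyl-3-(propan-2-yl)deca-2,6,8-trien-1-ol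
Product: 10 [(2R,3R)-3-[(3E,5E)-3-methylhepta-3,5-dien-1-yl]-3-(propan-2-yl)oxiran-2-yl]methanol
Conditions: Ti(OiPr)4 (10 mol %), D-(−)-diethyl tartrate (12 mol %), t-BuOOH, 4 Å MS, CH2Cl2, −20 °C
Reagents that add atoms: tert-butyl hydroperoxide, CC(C)(C)OO
Why: Sharpless asymmetric epoxidation touches only the allylic alcohol (the conjugated diene is inert to the titanium tartrate peroxide), and the D-(−)-tartrate should deliver oxygen to the face that gives the (2R,3R)-epoxide, which fixes the future C10 carbinol from the defined alkene geometry.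

Step 6
Reactants: 10 [(2R,3R)-3-[(3E,5E)-3-methylhepta-3,5-dien-1-yl]-3-(propan-2-yl)oxiran-2-yl]methanol
Product: 11 (3S,6E,8E)-6-methyl-3-(propan-2-yl)deca-6,8-diene-1,3-diol
Conditions: NaAlH2(OCH2CH2OMe)2, THF, 0 °C
Reagents that add atoms: none
Why: Hydride delivered from the aluminate bound to the primary oxygen opens the 2,3-epoxy alcohol at C2, away from the fully substituted carbon, so the 1,3-diol should form with the tertiary C–O bond and its configuration untouched.

Step 7
Reactants: 11 (3S,6E,8E)-6-methyl-3-(propan-2-yl)deca-6,8-diene-1,3-diol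
Product: 12 (3S,6E,8E)-6-methyl-3-(propan-2-yl)-1,3-bis[(triethylsilyl)oxy]deca-6,8-diene
Conditions: Et3SiOTf, 2,6-lutidine, CH2Cl2, −78 → 0 °C
Reagents that add atoms: triethylsilyl trifluoromethanesulfonate, CC[Si](CC)(CC)OS(=O)(=O)C(F)(F)F
Why: A silyl triflate with a hindered pyridine base silylates the tertiary as well as the primary hydroxyl without affecting the diene.

Step 8
Reactants: 12 (3S,6E,8E)-6-methyl-3-(propan-2-yl)-1,3-bis[(triethylsilyl)oxy]deca-6,8-diene
Product: 13 (3S,6E,8E)-6-methyl-3-(propan-2-yl)-3-[(triethylsilyl)oxy]deca-6,8-dienal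
Conditions: (COCl)2, DMSO, CH2Cl2, −78 → −30 °C; then Et3N, −78 → 0 °C
Reagents that add atoms: none
Why: Under Swern conditions a primary triethylsilyl ether is cleaved by the chlorosulfonium salt and oxidised in the same operation, while the hindered tertiary silyl ether should stay in place.

Step 9
Reactants: 13 (3S,6E,8E)-6-methyl-3-(propan-2-yl)-3-[(triethylsilyl)oxy]deca-6,8-dienal
Product: 14 (4S,7E,9E)-1,1-dichloro-7-methyl-4-(propan-2-yl)-4-[(triethylsilyl)oxy]undeca-7,9-dien-2-ol (C2 epimers)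
Conditions: CH2Cl2, LiN(iPr)2, THF, −100 °C; then 13, −100 → −78 °C; AcOH quench
Reagents that add atoms: dichloromethane, ClCCl
Why: Preformed dichloromethyllithium is a small carbenoid nucleophile that adds to aldehydes at low temperature faster than it enolises them (carbonyl 1,2-addition); the new carbinol centre is oxidised in the next step.

Step 10
Reactants: 14 (4S,7E,9E)-1,1-dichloro-7-methyl-4-(propan-2-yl)-4-[(triethylsilyl)oxy]undeca-7,9-dien-2-ol (C2 epimers)
Product: 15 (4S,7E,9E)-1,1-dichloro-7-methyl-4-(propan-2-yl)-4-[(triethylsilyl)oxy]undeca-7,9-dien-2-one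
Conditions: Dess–Martin periodinane, NaHCO3, CH2Cl2, 0 °C → rt
Reagents that add atoms: none
Why: Dess–Martin oxidation converts the electron-poor secondary alcohol into the ketone under buffered, non-enolising conditions that spare the silyl ether and the diene.

Step 11
Reactants: 15 (4S,7E,9E)-1,1-dichloro-7-methyl-4-(propan-2-yl)-4-[(triethylsilyl)oxy]undeca-7,9-dien-2-one
Product: 18 (3R,3aR,6R,8aR)-6,8a-dimethyl-3-(propan-2-yl)-3-[(triethylsilyl)oxy]-2,3,3a,5,6,8a-hexahydroazulen-4(1H)-one, via chloro-oxyallyl cation 16 (not isolated), via chloro ketone cycloadduct 17 (not isolated)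
Conditions: NaOCH2CF3 (1.2 equiv), CF3CH2OH, 0.01 M, 0 °C → rt; then Zn–Cu couple, NH4Cl, MeOH, rt (same flask)
Reagents that add atoms: none
Why: Trifluoroethoxide enolises the ketone toward C6 and chloride leaves from the dichloromethyl carbon C4, giving the chlorine-stabilised 2-oxidoallyl cation 16 (C4–C5–C6), which is captured by the tethered diene; zinc then reduces the C4–Cl bond of adduct 17 in the same flask. The closest known reaction type is the base-induced (4+3) cycloaddition of α-halo and α,α-dihalo ketones with dienes in trifluoroethanol, in its intramolecular form with a three-atom tether, followed by zinc dechlorination of the adduct. The cyclopentane closes by 5-exo attack of the methyl-bearing diene terminus C7 on C6, and the cycloheptenone by bond formation between C3 and C4, in one step or in two through a tertiary allyl cation. At C6, allylic 1,3-strain (helped by sodium bridging to the oxido oxygen) should hold the C10 silyloxy group in the plane of the cation and turn the isopropyl group away from the tether, so C5 ends cis to the C10 oxygen; at C7, the extended arrangement that a three-atom tether favours puts the methyl group trans to the C6 hydrogen and hence cis to the C10 oxygen; at C3, suprafacial addition to the (E,E)-diene puts the methyl group cis to C8, which leaves the C3 hydrogen on the β face for the later elimination. The step needs carbon–carbon closure at C3 to outrun displacement of chloride by the alkoxide and oxygen closure of the enolate; the second chlorine makes C4 a hindered, lone-pair-stabilised terminus, the solvent is a poor nucleophile, and the E geometry and methyl group of the diene terminus favour s-cis attack at the cation-stabilising carbon.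

Step 12
Reactants: 18 (3R,3aR,6R,8aR)-6,8a-dimethyl-3-(propan-2-yl)-3-[(triethylsilyl)oxy]-2,3,3a,5,6,8a-hexahydroazulen-4(1H)-one
Product: 19 (3R,3aR,6R,8aR)-3-hydroxy-6,8a-dimethyl-3-(propan-2-yl)-2,3,3a,5,6,8a-hexahydroazulen-4(1H)-one
Conditions: HF·pyridine, pyridine, THF, 0 °C → rt
Reagents that add atoms: none
Why: Buffered fluoride cleaves the tertiary silyl ether without base, so the β-hydroxy ketone should be released without retro-aldol cleavage or dehydration.

Step 13
Reactants: 19 (3R,3aR,6R,8aR)-3-hydroxy-6,8a-dimethyl-3-(propan-2-yl)-2,3,3a,5,6,8a-hexahydroazulen-4(1H)-one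
Product: 20 (3R,3aS,4S,6R,8aR)-6,8a-dimethyl-3-(propan-2-yl)-1,2,3,3a,4,5,6,8a-octahydroazulene-3,4-diol
Conditions: Me4NBH(OAc)3, MeCN/AcOH, −30 → 0 °C
Reagents that add atoms: none
Why: In this hydroxyl-directed (Evans–Saksena) reduction the β-oriented C10 oxygen binds the acetoxyborohydride and delivers hydride to the β face of the C5 carbonyl, which should give the 1,3-anti diol with the C5 hydroxyl α.

Step 14
Reactants: 21 4-hydroxybenzoic acid
Product: 23 4-[(triisopropylsilyl)oxy]benzoic acid, via bis-silylated acid 22 (not isolated)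
Conditions: iPr3SiCl, imidazole, DMF, rt; then AcOH/THF/H2O, rt
Reagents that add atoms: chlorotriisopropylsilane, CC(C)[Si](Cl)(C(C)C)C(C)C
Why: Phenol and acid are both silylated and the far more labile silyl ester is then hydrolysed selectively, leaving the base-robust aryl silyl ether (silylation with selective silyl ester hydrolysis).

Step 15
Reactants: 20 (3R,3aS,4S,6R,8aR)-6,8a-dimethyl-3-(propan-2-yl)-1,2,3,3a,4,5,6,8a-octahydroazulene-3,4-diol; 23 4-[(triisopropylsilyl)oxy]benzoic acid
Product: 24 (3R,3aS,4S,6R,8aR)-3-hydroxy-6,8a-dimethyl-3-(propan-2-yl)-1,2,3,3a,4,5,6,8a-octahydroazulen-4-yl 4-[(triisopropylsilyl)oxy]benzoate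
Conditions: DCC, DMAP (cat.), CH2Cl2, 0 °C → rt
Reagents that add atoms: none
Why: Steglich esterification should acylate the secondary C5 hydroxyl only, because the tertiary C10 hydroxyl is too hindered to react.

Step 16
Reactants: 24 (3R,3aS,4S,6R,8aR)-3-hydroxy-6,8a-dimethyl-3-(propan-2-yl)-1,2,3,3a,4,5,6,8a-octahydroazulen-4-yl 4-[(triisopropylsilyl)oxy]benzoate
Product: 25 C1–C2 α-epoxide of 24 (epoxide oxygen anti to the C7 methyl)
Conditions: mCPBA, NaHCO3, CH2Cl2, 0 °C
Reagents that add atoms: 3-chloroperoxybenzoic acid, OOC(=O)c1cccc(Cl)c1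
Why: In this Prilezhaev epoxidation of the only alkene the axial C7 methyl group shields the β face next to C1 while the C3 methyl group is equatorial, so the peracid should attack the α face.

Step 17
Reactants: 25 C1–C2 α-epoxide of 24
Product: 28 (3R,3aS,4S,8R,8aS)-3,8-dihydroxy-6,8a-dimethyl-3-(propan-2-yl)-1,2,3,3a,4,5,8,8a-octahydroazulen-4-yl 4-[(triisopropylsilyl)oxy]benzoate, via hydroxy selenide 26 (not isolated), via selenoxide 27 (not isolated)
Conditions: (PhSe)2, NaBH4, EtOH, rt → 60 °C; then THF, 30% aq. H2O2, 0 °C → rt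
Reagents that add atoms: none
Why: Phenylselenide opens the epoxide with inversion at C2, the carbon remote from the quaternary C7, which keeps the C1 hydroxyl α and puts selenium β, cis to the C3 hydrogen, so that selenoxide syn-elimination, which avoids the carbinol carbon, should form the C2=C3 alkene (epoxide to allylic alcohol transposition).

Step 18
Reactants: 28 (3R,3aS,4S,8R,8aS)-3,8-dihydroxy-6,8a-dimethyl-3-(propan-2-yl)-1,2,3,3a,4,5,8,8a-octahydroazulen-4-yl 4-[(triisopropylsilyl)oxy]benzoate; 29 (2Z)-2-methylbut-2-enoic acid (angelic acid)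
Product: 31 (3R,3aS,4S,8R,8aS)-3-hydroxy-6,8a-dimethyl-8-{[(2Z)-2-methylbut-2-enoyl]oxy}-3-(propan-2-yl)-1,2,3,3a,4,5,8,8a-octahydroazulen-4-yl 4-[(triisopropylsilyl)oxy]benzoate, via angelic mixed anhydride 30 (not isolated)
Conditions: 29, 2,4,6-Cl3C6H2COCl, Et3N, PhMe, rt; then 28, 80 °C
Reagents that add atoms: none
Why: Yamaguchi-type acylation through the preformed mixed anhydride, run without a nucleophilic catalyst, should transfer the angeloyl group to the secondary allylic hydroxyl without Z-to-E isomerisation, and the tertiary hydroxyl does not react.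

Step 19
Reactants: 31 (3R,3aS,4S,8R,8aS)-3-hydroxy-6,8a-dimethyl-8-{[(2Z)-2-methylbut-2-enoyl]oxy}-3-(propan-2-yl)-1,2,3,3a,4,5,8,8a-octahydroazulen-4-yl 4-[(triisopropylsilyl)oxy]benzoate
Product: 32 (3R,3aS,4S,8R,8aS)-3-hydroxy-6,8a-dimethyl-8-{[(2Z)-2-methylbut-2-enoyl]oxy}-3-(propan-2-yl)-1,2,3,3a,4,5,8,8a-octahydroazulen-4-yl 4-hydroxybenzoate
Conditions: Bu4NF, AcOH, THF, 0 °C
Reagents that add atoms: none
Why: Buffered fluoride cleaves the aryl silyl ether rapidly (desilylation) and should leave both esters, the angelate geometry and the tertiary alcohol untouched.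

Compound list
1 | (E)-but-2-enal (crotonaldehyde) | C/C=C/C=O | starting material
2 | 2-(triphenylphosphoranylidene)propanal | CC(C=O)=P(c1ccccc1)(c1ccccc1)c1ccccc1 | starting material
3 | (2E,4E)-2-methylhexa-2,4-dienal | O=C/C(C)=C/C=C/C | intermediate
4 | (3E,5E)-3-methylhepta-1,3,5-triene | C=C/C(C)=C/C=C/C | intermediate
5 | 4-methylpent-2-yn-1-ol | CC(C)C#CCO | starting material
6 | sodium 2,2-bis(2-methoxyethoxy)-3-(propan-2-yl)-2,5-dihydro-1,2-oxaluminol-2-uide (cyclic alkenylalanate) | CC(C)C1=CCO[Al-]1(OCCOC)OCCOC.[Na+] | intermediate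
7 | (2Z)-3-iodo-4-methylpent-2-en-1-ol | CC(C)/C(I)=C/CO | intermediate
8 | 9-[(3E,5E)-3-methylhepta-3,5-dien-1-yl]-9-borabicyclo[3.3.1]nonane | C(C/C(C)=C/C=C/C)B1C2CCCC1CCC2 | intermediate
9 | (2E,6E,8E)-6-methyl-3-(propan-2-yl)deca-2,6,8-trien-1-ol | OC/C=C(/C(C)C)CC/C(C)=C/C=C/C | intermediate
10 | [(2R,3R)-3-[(3E,5E)-3-methylhepta-3,5-dien-1-yl]-3-(propan-2-yl)oxiran-2-yl]methanol | OC[C@H]1O[C@@]1(C(C)C)CC/C(C)=C/C=C/C | intermediate
11 | (3S,6E,8E)-6-methyl-3-(propan-2-yl)deca-6,8-diene-1,3-diol | OCC[C@](O)(C(C)C)CC/C(C)=C/C=C/C | intermediate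
12 | (3S,6E,8E)-6-methyl-3-(propan-2-yl)-1,3-bis[(triethylsilyl)oxy]deca-6,8-diene | CC[Si](CC)(CC)OCC[C@](O[Si](CC)(CC)CC)(C(C)C)CC/C(C)=C/C=C/C | intermediate
13 | (3S,6E,8E)-6-methyl-3-(propan-2-yl)-3-[(triethylsilyl)oxy]deca-6,8-dienal | O=CC[C@](O[Si](CC)(CC)CC)(C(C)C)CC/C(C)=C/C=C/C | intermediate
14 | (4S,7E,9E)-1,1-dichloro-7-methyl-4-(propan-2-yl)-4-[(triethylsilyl)oxy]undeca-7,9-dien-2-ol (C2 epimers, centre left open) | ClC(Cl)C(O)C[C@](O[Si](CC)(CC)CC)(C(C)C)CC/C(C)=C/C=C/C | intermediate
15 | (4S,7E,9E)-1,1-dichloro-7-methyl-4-(propan-2-yl)-4-[(triethylsilyl)oxy]undeca-7,9-dien-2-one (cycloaddition precursor) | ClC(Cl)C(=O)C[C@](O[Si](CC)(CC)CC)(C(C)C)CC/C(C)=C/C=C/C | intermediate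
16 | 1-chloro-2-oxidoallyl cation derived from 15 (zwitterion, C4–C5–C6) | ClC=C([O-])[CH+][C@](O[Si](CC)(CC)CC)(C(C)C)CC/C(C)=C/C=C/C | intermediate
17 | 5-chloro-6,8a-dimethyl-3-(propan-2-yl)-3-[(triethylsilyl)oxy]-2,3,3a,5,6,8a-hexahydroazulen-4(1H)-one, configured as 18 at its other centres (chlorine on skeleton C4, epimers, centre left open) | C1=C[C@H](C)C(Cl)C(=O)[C@@H]2[C@]1(C)CC[C@@]2(O[Si](CC)(CC)CC)C(C)C | intermediate
18 | (3R,3aR,6R,8aR)-6,8a-dimethyl-3-(propan-2-yl)-3-[(triethylsilyl)oxy]-2,3,3a,5,6,8a-hexahydroazulen-4(1H)-one (trans-fused; C3 methyl α, C7 methyl β, C10 oxygen β) | C1=C[C@H](C)CC(=O)[C@@H]2[C@]1(C)CC[C@@]2(O[Si](CC)(CC)CC)C(C)C | intermediate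
19 | (3R,3aR,6R,8aR)-3-hydroxy-6,8a-dimethyl-3-(propan-2-yl)-2,3,3a,5,6,8a-hexahydroazulen-4(1H)-one | C1=C[C@H](C)CC(=O)[C@@H]2[C@]1(C)CC[C@@]2(O)C(C)C | intermediate
20 | (3R,3aS,4S,6R,8aR)-6,8a-dimethyl-3-(propan-2-yl)-1,2,3,3a,4,5,6,8a-octahydroazulene-3,4-diol (C5 hydroxyl α) | C1=C[C@H](C)C[C@H](O)[C@@H]2[C@]1(C)CC[C@@]2(O)C(C)C | intermediate
21 | 4-hydroxybenzoic acid | OC(=O)c1ccc(O)cc1 | starting material
22 | triisopropylsilyl 4-[(triisopropylsilyl)oxy]benzoate | CC(C)[Si](C(C)C)(C(C)C)Oc1ccc(cc1)C(=O)O[Si](C(C)C)(C(C)C)C(C)C | intermediate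
23 | 4-[(triisopropylsilyl)oxy]benzoic acid | CC(C)[Si](C(C)C)(C(C)C)Oc1ccc(cc1)C(O)=O | intermediate
24 | (3R,3aS,4S,6R,8aR)-3-hydroxy-6,8a-dimethyl-3-(propan-2-yl)-1,2,3,3a,4,5,6,8a-octahydroazulen-4-yl 4-[(triisopropylsilyl)oxy]benzoate | C1=C[C@H](C)C[C@H](OC(=O)c3ccc(O[Si](C(C)C)(C(C)C)C(C)C)cc3)[C@@H]2[C@]1(C)CC[C@@]2(O)C(C)C | intermediate
25 | C1–C2 α-epoxide of 24 (oxygen anti to the C7 methyl; C1 and C2 hydrogens β) | C[C@@H]1C[C@H](OC(=O)c2ccc(O[Si](C(C)C)(C(C)C)C(C)C)cc2)[C@@H]2[C@](C)(CC[C@@]2(O)C(C)C)[C@@H]2O[C@H]12 | intermediate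
26 | hydroxy selenide from 25 (C1 hydroxyl α, C2 phenylselanyl β) | C[C@@H]1C[C@H](OC(=O)c2ccc(O[Si](C(C)C)(C(C)C)C(C)C)cc2)[C@@H]2[C@](C)(CC[C@@]2(O)C(C)C)[C@H](O)[C@H]1[Se]c1ccccc1 | intermediate
27 | selenoxide of 26 (selenium centre left open) | C[C@@H]1C[C@H](OC(=O)c2ccc(O[Si](C(C)C)(C(C)C)C(C)C)cc2)[C@@H]2[C@](C)(CC[C@@]2(O)C(C)C)[C@H](O)[C@H]1[Se](=O)c1ccccc1 | intermediate
28 | (3R,3aS,4S,8R,8aS)-3,8-dihydroxy-6,8a-dimethyl-3-(propan-2-yl)-1,2,3,3a,4,5,8,8a-octahydroazulen-4-yl 4-[(triisopropylsilyl)oxy]benzoate (C1 hydroxyl α, C2=C3 alkene) | O[C@@H]1C=C(C)C[C@H](OC(=O)c2ccc(O[Si](C(C)C)(C(C)C)C(C)C)cc2)[C@@H]2[C@]1(C)CC[C@@]2(O)C(C)C | intermediate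
29 | (2Z)-2-methylbut-2-enoic acid (angelic acid) | C/C=C(/C)C(O)=O | starting material
30 | (2Z)-2-methylbut-2-enoic 2,4,6-trichlorobenzoic anhydride | C/C=C(/C)C(=O)OC(=O)c1c(Cl)cc(Cl)cc1Cl | intermediate
31 | (3R,3aS,4S,8R,8aS)-3-hydroxy-6,8a-dimethyl-8-{[(2Z)-2-methylbut-2-enoyl]oxy}-3-(propan-2-yl)-1,2,3,3a,4,5,8,8a-octahydroazulen-4-yl 4-[(triisopropylsilyl)oxy]benzoate | C/C=C(/C)C(=O)O[C@@H]1C=C(C)C[C@H](OC(=O)c2ccc(O[Si](C(C)C)(C(C)C)C(C)C)cc2)[C@@H]2[C@]1(C)CC[C@@]2(O)C(C)C | intermediate
32 | (3R,3aS,4S,8R,8aS)-3-hydroxy-6,8a-dimethyl-8-{[(2Z)-2-methylbut-2-enoyl]oxy}-3-(propan-2-yl)-1,2,3,3a,4,5,8,8a-octahydroazulen-4-yl 4-hydroxybenzoate | C/C=C(/C)C(=O)O[C@@H]1C=C(C)C[C@H](OC(=O)c2ccc(O)cc2)[C@@H]2[C@]1(C)CC[C@@]2(O)C(C)C | target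

Total step count: 19. Longest linear sequence: 17 steps (steps 1, 2, 4–13, 15–19); steps 3 and 14 are side branches.

Steps most likely to fail

1. Step 11. The tether may fold so that C6 closes on the other face while C7 is set correctly, which gives the cis ring fusion; this is loss of control over the C6 configuration during ring closure. The fallback sets C6 after the cyclisation instead of during it. Setting out from 15, the same cyclisation and zinc reduction would then deliver the cis-fused C6 epimer (3R,3aS,6R,8aR)-6,8a-dimethyl-3-(propan-2-yl)-3-[(triethylsilyl)oxy]-2,3,3a,5,6,8a-hexahydroazulen-4(1H)-one F1. F1 is equilibrated through its C5–C6 enolate (DBU, PhMe, 60 °C). Protonation on the α face, away from the C7 methyl and the C10 silyloxy group, and relief of the cis relationship between C5 and the isopropyl group should lead to 18, where the route is rejoined.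

2. Step 18. Acyl transfer to the hindered, axial, neopentyl-type C1 hydroxyl may be slow, and the acyl donor may isomerise from Z to E at the temperature needed. The fallback builds the Z-alkene on the ester instead of transferring it. Setting out from 28, esterification with 2-[bis(2,2,2-trifluoroethoxy)phosphoryl]propanoic acid (DCC, DMAP, CH2Cl2) gives the C1 2-[bis(2,2,2-trifluoroethoxy)phosphoryl]propanoate F3. Still–Gennari olefination of F3 with acetaldehyde (KN(SiMe3)2, 18-crown-6, THF, −78 °C) is Z-selective and should give 31, where the route is rejoined.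

3. Step 16. The peracid may attack the β face (poor facial selectivity), which would put the C1 oxygen on the wrong side and leave no syn hydrogen for the elimination. The fallback delivers the oxygen by anti opening instead of direct transfer. Setting out from 24, NBS in aqueous THF forms the bromonium ion on the face the electrophile prefers and water opens it from the other face, giving the trans-bromohydrin (C1 bromide β, C2 hydroxyl α) F2. Ring closure of F2 with K2CO3 (THF/MeOH, 0 °C) places the oxygen on the face opposite to the one reached by direct epoxidation and should give 25, where the route is rejoined.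

Further compounds
F1 | step 11 | (3R,3aS,6R,8aR)-6,8a-dimethyl-3-(propan-2-yl)-3-[(triethylsilyl)oxy]-2,3,3a,5,6,8a-hexahydroazulen-4(1H)-one (cis-fused C6 epimer of 18) | C1=C[C@H](C)CC(=O)[C@H]2[C@]1(C)CC[C@@]2(O[Si](CC)(CC)CC)C(C)C
F2 | step 16 | trans-bromohydrin of 24 (C1 bromide β, C2 hydroxyl α) | C[C@@H]1C[C@H](OC(=O)c2ccc(O[Si](C(C)C)(C(C)C)C(C)C)cc2)[C@@H]2[C@](C)(CC[C@@]2(O)C(C)C)[C@@H](Br)[C@@H]1O
F3 | step 18 | C1 2-[bis(2,2,2-trifluoroethoxy)phosphoryl]propanoate of 28 | CC(C(=O)O[C@@H]1C=C(C)C[C@H](OC(=O)c2ccc(O[Si](C(C)C)(C(C)C)C(C)C)cc2)[C@@H]2[C@]1(C)CC[C@@]2(O)C(C)C)P(=O)(OCC(F)(F)F)OCC(F)(F)F
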